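**Retrosynthetic overview**

1. Locants: ring A = C1(OH)–C2–C3(Cl)–C4(Me, side chain)–C5(H)–C10(Me); ring B = C5–C6–C7=C8(CO2Me)–C9(CHO)–C10; C11 = aldehyde carbon, C12 = ester carbon; β = face of the C10 methyl, α = the opposite face.
2. Late stage: 3β-Cl by SN2 inversion of a 3α-alcohol made from a C3 ketone; side-chain carbinol by ligand-controlled isopropenyl addition to an aldehyde; C4 quaternary centre by C-alkylation of a regiodefined C3/C4 enolate anti to the C10 methyl; C11 aldehyde by late oxidation.
3. Ring B (formed last) is closed at C6–C7: one-electron reduction of a ring-A cyclopropyl ketone opens the three-membered ring, the C6 radical adds to C7 of a β-methoxyacrylate on C9, and methoxide then leaves. The enabling feature is the bicyclo[4.1.0]heptan-2-one unit of ring A: the C3 carbonyl is conjugated with the C4–C5–C6 cyclopropane, whose exocyclic C4–C6 bond is aligned with the carbonyl π-system, and C6 reaches C7 through C5–C10–C9–C8 so that a six-membered ring results.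
4. The cyclopropane comes from the ring-A enone (sulfoxonium ylide, cis to the C10 methyl); C9 comes from convex-face alkylation of a temporary cis-fused γ-lactone (C11 carbonyl, oxygen on C1) that is later reduced away.
5. Ring A (formed first) by ring-closing metathesis of an acyclic diol whose C1/C10 pair is set in one iridium-catalysed tert-(hydroxy)prenylation of 4-methylpent-4-en-1-ol with isoprene monoxide; C9, C5, C4 and C3 are relayed from this pair by substrate control.

Key step: step 12

Assumption: the (R)-Tol-BINAP iridium catalyst in step 1 is taken to give diol 3 as drawn; if the sense of induction is the opposite, the (S)-ligand is used (the anti relationship of the two new centres does not depend on this choice).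

**Route**

Step 1
Reactants: 1 4-methylpent-4-en-1-ol; 2 2-methyl-2-vinyloxirane (isoprene monoxide, racemic)
Product: 3 (2S,3S)-2-ethenyl-2,6-dimethylhept-6-ene-1,3-diol
Conditions: [Ir(cod)Cl]2, (R)-Tol-BINAP, 4-cyano-3-nitrobenzoic acid, allyl acetate, Cs2CO3 (preformed π-allyl iridium C,O-benzoate complex, 5 mol%), K3PO4 (5 mol%), THF, 60 °C
Reagents that add atoms: none
Why: Iridium-catalysed transfer-hydrogenative tert-(hydroxy)prenylation (a redox-neutral carbonyl allylation run from the alcohol oxidation level) joins the carbinol carbon of 1 to the substituted allyl terminus derived from 2 through a closed chair transition state, which should set the C1 carbinol and the C10 quaternary centre anti (OH anti to CH2OH), with the absolute sense fixed by the ligand.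

Step 2
Reactants: 3 (2S,3S)-2-ethenyl-2,6-dimethylhept-6-ene-1,3-diol
Product: 4 (1S,2S)-2-(hydroxymethyl)-2,4-dimethylcyclohex-3-en-1-ol
Conditions: second-generation Grubbs catalyst (3 mol%), CH2Cl2, 40 °C
Reagents that add atoms: none
Why: Ring-closing olefin metathesis of the vinyl group with the 1,1-disubstituted alkene closes ring A as the C4=C5 trisubstituted cyclohexene with loss of ethylene and touches no stereocentre.

Step 3
Reactants: 4 (1S,2S)-2-(hydroxymethyl)-2,4-dimethylcyclohex-3-en-1-ol
Product: 5 (1R,6S)-6-hydroxy-1,3-dimethylcyclohex-2-ene-1-carbaldehyde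
Conditions: TEMPO (10 mol%), PhI(OAc)2 (1.1 equiv), CH2Cl2, rt
Reagents that add atoms: none
Why: TEMPO/PhI(OAc)2 oxidation is selective for the primary alcohol over the hindered secondary C1 carbinol and stops at the aldehyde, whose quaternary α-carbon cannot epimerise.

Step 4
Reactants: 5 (1R,6S)-6-hydroxy-1,3-dimethylcyclohex-2-ene-1-carbaldehyde
Product: 6 enol ether 2-(2-methoxyethenyl)-2,4-dimethylcyclohex-3-en-1-ol (ring configuration of 4, E/Z mixture)
Conditions: MeOCH2PPh3Cl (3 equiv), KN(SiMe3)2 (2.9 equiv), THF, −78 → 0 °C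
Reagents that add atoms: (methoxymethyl)triphenylphosphonium chloride (COC[P+](c1ccccc1)(c1ccccc1)c1ccccc1.[Cl-])
Why: Wittig methoxymethylenation adds the one-carbon unit C11 to the hindered aldehyde, with excess ylide at low temperature meant to outpace retro-aldol cleavage of the β-alkoxide; no stereocentre is formed and the alkene geometry is irrelevant.

Step 5
Reactants: 6 enol ether
Product: 8 cis-fused γ-lactone (3aR,7aS)-3a,5-dimethyl-3a,6,7,7a-tetrahydro-1-benzofuran-2(3H)-one, via lactol 7 (not isolated)
Conditions: CrO3, H2SO4, H2O, acetone (Jones reagent), 0 °C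
Reagents that add atoms: water (O)
Why: Acid hydrolysis of the enol ether gives the aldehyde, which the cis C1 hydroxyl traps as a five-membered lactol that is oxidised in the same pot (Jones oxidation) to a temporary cis-fused γ-lactone tying C1–O to C11 and making C9 an enolisable, face-differentiated position.

Step 6
Reactants: 8 cis-fused γ-lactone
Product: 10 C9-alkylated lactone (CH2CO2Me on the lactone α-carbon, cis to the angular methyl), via lithium enolate 9 (not isolated)
Conditions: LiN(i-Pr)2, THF, −78 °C; BrCH2CO2Me, DMPU, −78 → −40 °C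
Reagents that add atoms: methyl bromoacetate (COC(=O)CBr)
Why: Alkylation of the lithium enolate of a cis-fused bicyclic γ-lactone should take place on the convex face, cis to the angular C10 methyl and away from the carbocycle, which sets C9 with the C8 acetate arm in the configuration of the target.

Step 7
Reactants: 10 C9-alkylated lactone
Product: 13 (E)-β-methoxyacrylate lactone, via ester enolate 11 (not isolated), via formyl-ester enolate 12 (not isolated)
Conditions: LiN(i-Pr)2 (1.1 equiv), THF, −78 °C; HCO2Me, −78 → 0 °C; then Me2SO4, DMPU, 0 °C → rt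
Reagents that add atoms: methyl formate (COC=O); dimethyl sulfate (COS(=O)(=O)OC)
Why: Kinetic deprotonation at the unhindered ester α-CH2 (C8) instead of the neopentyl lactone methine, Claisen formylation and O-methylation of the formyl-ester enolate (the standard β-methoxyacrylate synthesis) install C7 as an acceptor carbon carrying its own leaving group, while C9 is not deprotonated and keeps its configuration.

Step 8
Reactants: 13 (E)-β-methoxyacrylate lactone
Product: 14 diol (1α-OH, C11–OH; ring-A C4=C5 alkene; β-methoxyacrylate on C9)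
Conditions: LiBH4, THF, 0 °C; aq. NH4Cl
Reagents that add atoms: none
Why: LiBH4 reduces lactones much faster than the electron-rich β-methoxyacrylate ester (a vinylogous carbonate), so the temporary lactone is removed as the C1/C11 diol with all stereocentres intact.

Step 9
Reactants: 14 diol
Product: 15 bis(tert-butyldimethylsilyl) ether of 14
Conditions: t-BuMe2SiOTf (2.5 equiv), 2,6-lutidine, CH2Cl2, −78 → 0 °C
Reagents that add atoms: tert-butyldimethylsilyl trifluoromethanesulfonate (CC(C)(C)[Si](C)(C)OS(=O)(=O)C(F)(F)F)
Why: Silyl triflate/2,6-lutidine silylation protects the primary C11 and the hindered secondary C1 hydroxyl in one operation and blocks lactonisation of the γ-hydroxy ester.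

Step 10
Reactants: 15 bis(silyl) ether
Product: 16 ring-A enone (C3 ketone, C4=C5)
Conditions: Rh2(cap)4 (1 mol%), t-BuOOH (5 equiv), K2CO3, CH2Cl2, rt
Reagents that add atoms: tert-butyl hydroperoxide (CC(C)(C)OO)
Why: Dirhodium caprolactamate/t-BuOOH allylic oxidation converts the only allylic ring methylene (C3; the other allylic ring position, C10, is quaternary) into the enone and so supplies the C3 carbonyl that will activate the cyclopropane.

Step 11
Reactants: 16 ring-A enone
Product: 17 cyclopropyl ketone (C4–C5–C6 cyclopropane, C6 cis to the C10 methyl)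
Conditions: Me3S(O)I, NaH, DMSO, rt
Reagents that add atoms: trimethylsulfoxonium iodide (C[S+](C)(C)=O.[I-])
Why: Corey–Chaykovsky cyclopropanation adds the CH2 that becomes C6 across C4=C5 by conjugate addition and ring closure, and attack at C5 should occur anti to the bulky C9 branch on C10 and to the 1α-silyloxy group, i.e. cis to the C10 methyl, which fixes C5.

Step 12
Reactants: 17 cyclopropyl ketone
Product: 21 enol silane of the ring-closed enoate (trans-fused rings A and B, C3–OSiMe3 enol ether), via C6 radical 18 (not isolated), via bis-enolate 19 (not isolated), via samarium enolate 20 (not isolated)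
Conditions: SmI2 (2.2 equiv, slow addition), HMPA, THF, −78 → −20 °C; then Me3SiCl, Et3N, −78 °C → rt
Reagents that add atoms: chlorotrimethylsilane (C[Si](C)(C)Cl)
Why: SmI2/HMPA transfers one electron to the C3 ketone, and the ketyl opens the fused cyclopropane at the exocyclic C4–C6 bond (the bond aligned with the ketyl π-system), giving the C3/C4 samarium enolate and a primary radical at C6. The closest known reaction type is the SmI2-induced cyclopropyl-ketone fragmentation–radical cyclisation tandem, ended here by the familiar β-alkoxide loss from a samarium ester enolate. Ring B closes in the 6-endo-trig mode: C6 adds to C7, the less substituted β-carbon of the α-branched β-methoxyacrylate, so 5-exo attack at the fully substituted C8 should not compete; a second electron turns the C8 radical into the ester enolate, which expels methoxide and leaves the C7=C8 enoate. No new stereocentre is created: the trans ring fusion is relayed from the cyclopropane, whose C6 sits cis to the C10 methyl, and C9 is untouched. The step needs ketone over acrylate reduction (secured by the electron-rich β-methoxy acrylate), cyclisation before reduction of the C6 radical (secured by slow SmI2 addition and the activated acceptor), and regiospecific capture of the C3/C4 enolate (secured by silylation before any proton source is added).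

Step 13
Reactants: 21 enol silane
Product: 22 keto aldehyde (C4 quaternary: β-methyl, α-CH2CH2CHO; C3 ketone)
Conditions: acrolein, BF3·OEt2 (cat.), i-PrOH (1 equiv), CH2Cl2, −78 °C
Reagents that add atoms: acrolein (C=CC=O)
Why: Mukaiyama–Michael addition of the tetrasubstituted enol silane to acrolein creates the C4 quaternary centre, and the electrophile should enter on the α face, anti to the syn-axial C10 methyl and to C6 on C5 (as in alkylations of 4-methyl enolates of 10-methyl-3-decalones), leaving the C4 methyl axial (β).

Step 14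
Reactants: 22 keto aldehyde
Product: 23 allylic alcohol ((R)-carbinol in the side chain)
Conditions: 2-bromopropene, CrCl2 (4 equiv), NiCl2 (2 mol%), chiral oxazoline–sulfonamide ligand (4.4 equiv), Et3N, THF, rt
Reagents that add atoms: 2-bromopropene (CC(Br)=C)
Why: The Nozaki–Hiyama–Kishi reaction adds the isopropenyl chromium reagent to the aldehyde only (the hindered C3 ketone and the enoate are inert), and the chiral ligand on chromium, used as the enantiomer that gives the (R)-carbinol, sets this remote stereocentre by reagent control.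

Step 15
Reactants: 23 allylic alcohol
Product: 24 tris(silyl) ether ketone
Conditions: t-BuMe2SiCl, imidazole, DMF, rt
Reagents that add atoms: tert-butyldimethylsilyl chloride (CC(C)(C)[Si](C)(C)Cl)
Why: Standard silylation protects the allylic carbinol so that only the C3 hydroxyl made in the next step is substituted later.

Step 16
Reactants: 24 tris(silyl) ether ketone
Product: 25 3α-alcohol (axial)
Conditions: LiBH(s-Bu)3, THF, −78 → −40 °C; H2O
Reagents that add atoms: none
Why: The bulky hydride should attack the C3 ketone from the equatorial (β) side, away from the axial 1α-silyloxy group, to give the axial 3α-alcohol (substrate-controlled ketone reduction).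

Step 17
Reactants: 25 3α-alcohol
Product: 26 3β-chloride
Conditions: PPh3, CCl4, 2,6-di-tert-butylpyridine, toluene, 70 °C
Reagents that add atoms: carbon tetrachloride (ClC(Cl)(Cl)Cl)
Why: Appel chlorination displaces the axial oxyphosphonium group by chloride with inversion (SN2), placing chlorine equatorial (3β), and the axial leaving group in a buffered, non-ionising medium is chosen to disfavour elimination and methyl migration at this neopentyl position.

Step 18
Reactants: 26 3β-chloride
Product: 27 primary alcohol (C11–OH; the two secondary silyl ethers retained)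
Conditions: HF·pyridine, pyridine, THF, 0 °C
Reagents that add atoms: none
Why: Buffered HF·pyridine cleaves the primary silyl ether much faster than the two secondary ones (selective desilylation), and the γ-hydroxy enoate is used at once to avoid lactonisation.

Step 19
Reactants: 27 primary alcohol
Product: 28 aldehyde (C11 = CHO; the two secondary silyl ethers retained)
Conditions: Dess–Martin periodinane, NaHCO3, CH2Cl2, 0 °C → rt
Reagents that add atoms: none
Why: Dess–Martin oxidation under buffered, non-basic conditions gives the β,γ-unsaturated aldehyde without epimerising C9.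

Step 20
Reactants: 28 aldehyde
Product: 29 CNP0159496.2 (target)
Conditions: HF·pyridine (excess), THF, rt
Reagents that add atoms: none
Why: Acidic fluoride removes the two secondary silyl ethers without base, so the epimerisable C9 centre next to the aldehyde and the allylic carbinol should survive and the target is released.

**Compound list**

1 | 4-methylpent-4-en-1-ol | CC(=C)CCCO | starting material
2 | 2-methyl-2-vinyloxirane (isoprene monoxide, racemic) | C=CC1(C)CO1 | starting material
3 | (2S,3S)-2-ethenyl-2,6-dimethylhept-6-ene-1,3-diol | C=C(C)CC[C@H](O)[C@](C)(CO)C=C | intermediate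
4 | (1S,2S)-2-(hydroxymethyl)-2,4-dimethylcyclohex-3-en-1-ol | O[C@H]1CCC(C)=C[C@@]1(C)CO | intermediate
5 | (1R,6S)-6-hydroxy-1,3-dimethylcyclohex-2-ene-1-carbaldehyde | O[C@H]1CCC(C)=C[C@@]1(C)C=O | intermediate
6 | enol ether: 2-(2-methoxyethenyl)-2,4-dimethylcyclohex-3-en-1-ol, ring configuration of 4, E/Z mixture | O[C@H]1CCC(C)=C[C@@]1(C)C=COC | intermediate
7 | lactol: cis-fused 3a,5-dimethyl-2,3,3a,6,7,7a-hexahydro-1-benzofuran-2-ol (anomers) | OC1C[C@]2(C)C=C(C)CC[C@@H]2O1 | intermediate (not isolated)
8 | (3aR,7aS)-3a,5-dimethyl-3a,6,7,7a-tetrahydro-1-benzofuran-2(3H)-one (cis-fused γ-lactone; carbonyl = C11, ring oxygen on C1) | O=C1C[C@]2(C)C=C(C)CC[C@@H]2O1 | intermediate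
9 | lithium enolate of lactone 8 | [Li+].[O-]C1=C[C@]2(C)C=C(C)CC[C@@H]2O1 | intermediate (not isolated)
10 | lactone 8 with CH2CO2Me on the lactone α-carbon (C9), cis to the angular methyl | O=C1[C@@H](CC(=O)OC)[C@]2(C)C=C(C)CC[C@@H]2O1 | intermediate
11 | lithium ester enolate of 10 (enolate at C8) | O=C1[C@@H](C=C([O-])OC)[C@]2(C)C=C(C)CC[C@@H]2O1.[Li+] | intermediate (not isolated)
12 | lithium enolate of the C8-formyl ester | O=C1[C@@H](C(=C[O-])C(=O)OC)[C@]2(C)C=C(C)CC[C@@H]2O1.[Li+] | intermediate (not isolated)
13 | lactone 8 with the (E)-β-methoxyacrylate unit (C8(CO2Me)=C7H–OMe) on C9 | O=C1[C@@H](/C(=C\OC)C(=O)OC)[C@]2(C)C=C(C)CC[C@@H]2O1 | intermediate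
14 | diol: ring-A cyclohexene (C4=C5) with 1α-OH and 10β-Me; C9 carries CH2OH (C11) and the (E)-β-methoxyacrylate | CO/C=C(\[C@H](CO)[C@]1(C)C=C(C)CC[C@@H]1O)C(=O)OC | intermediate
15 | bis(tert-butyldimethylsilyl) ether of 14 (1α-OTBS, 11-OTBS) | CO/C=C(\[C@H](CO[Si](C)(C)C(C)(C)C)[C@]1(C)C=C(C)CC[C@@H]1O[Si](C)(C)C(C)(C)C)C(=O)OC | intermediate
16 | ring-A enone (C3=O, C4(Me)=C5H) derived from 15 | CO/C=C(\[C@H](CO[Si](C)(C)C(C)(C)C)[C@]1(C)C=C(C)C(=O)C[C@@H]1O[Si](C)(C)C(C)(C)C)C(=O)OC | intermediate
17 | cyclopropyl ketone: bicyclo[4.1.0]heptan-2-one ring A (C3=O; cyclopropane C4(Me)–C5(H)–C6H2, C6 cis to the C10 methyl) | CO/C=C(\[C@H](CO[Si](C)(C)C(C)(C)C)[C@]1(C)[C@H]2C[C@@]2(C)C(=O)C[C@@H]1O[Si](C)(C)C(C)(C)C)C(=O)OC | intermediate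
18 | ring-opened species: C3/C4 samarium enolate with a primary radical at C6 | CO/C=C(\[C@H](CO[Si](C)(C)C(C)(C)C)[C@]1(C)[C@@H]([CH2])C(C)=C(O[Sm](I)I)C[C@@H]1O[Si](C)(C)C(C)(C)C)C(=O)OC | intermediate (not isolated)
19 | ring-closed bis(samarium enolate): C7–OMe, ester enolate at C8, ketone enolate at C3/C4 | COC(O[Sm](I)I)=C1C(OC)C[C@H]2C(C)=C(O[Sm](I)I)C[C@H](O[Si](C)(C)C(C)(C)C)[C@]2(C)[C@H]1CO[Si](C)(C)C(C)(C)C | intermediate (not isolated)
20 | C3/C4 samarium enolate of the ring-closed C7=C8 enoate | COC(=O)C1=CC[C@H]2C(C)=C(O[Sm](I)I)C[C@H](O[Si](C)(C)C(C)(C)C)[C@]2(C)[C@H]1CO[Si](C)(C)C(C)(C)C | intermediate (not isolated)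
21 | enol silane: trans-fused decalin, C7=C8–CO2Me, C3(OSiMe3)=C4(Me), 1α-OTBS, 11-OTBS, 5α-H, 10β-Me | COC(=O)C1=CC[C@H]2C(C)=C(O[Si](C)(C)C)C[C@H](O[Si](C)(C)C(C)(C)C)[C@]2(C)[C@H]1CO[Si](C)(C)C(C)(C)C | intermediate
22 | keto aldehyde: C3 ketone, C4 with β-Me and α-CH2CH2CHO | COC(=O)C1=CC[C@H]2[C@](C)(CCC=O)C(=O)C[C@H](O[Si](C)(C)C(C)(C)C)[C@]2(C)[C@H]1CO[Si](C)(C)C(C)(C)C | intermediate
23 | allylic alcohol: side chain CH2CH2–(R)-CH(OH)–C(Me)=CH2 on C4, C3 ketone | COC(=O)C1=CC[C@H]2[C@](C)(CC[C@@H](O)C(C)=C)C(=O)C[C@H](O[Si](C)(C)C(C)(C)C)[C@]2(C)[C@H]1CO[Si](C)(C)C(C)(C)C | intermediate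
24 | tris(silyl) ether ketone (side-chain OTBS, 1α-OTBS, 11-OTBS) | COC(=O)C1=CC[C@H]2[C@](C)(CC[C@@H](O[Si](C)(C)C(C)(C)C)C(C)=C)C(=O)C[C@H](O[Si](C)(C)C(C)(C)C)[C@]2(C)[C@H]1CO[Si](C)(C)C(C)(C)C | intermediate
25 | 3α-alcohol (axial OH at C3) | COC(=O)C1=CC[C@H]2[C@](C)(CC[C@@H](O[Si](C)(C)C(C)(C)C)C(C)=C)[C@H](O)C[C@H](O[Si](C)(C)C(C)(C)C)[C@]2(C)[C@H]1CO[Si](C)(C)C(C)(C)C | intermediate
26 | 3β-chloride (equatorial Cl at C3) | COC(=O)C1=CC[C@H]2[C@](C)(CC[C@@H](O[Si](C)(C)C(C)(C)C)C(C)=C)[C@@H](Cl)C[C@H](O[Si](C)(C)C(C)(C)C)[C@]2(C)[C@H]1CO[Si](C)(C)C(C)(C)C | intermediate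
27 | primary alcohol (C11–OH) | COC(=O)C1=CC[C@H]2[C@](C)(CC[C@@H](O[Si](C)(C)C(C)(C)C)C(C)=C)[C@@H](Cl)C[C@H](O[Si](C)(C)C(C)(C)C)[C@]2(C)[C@H]1CO | intermediate
28 | aldehyde (C11 = CHO), bis(silyl) ether | COC(=O)C1=CC[C@H]2[C@](C)(CC[C@@H](O[Si](C)(C)C(C)(C)C)C(C)=C)[C@@H](Cl)C[C@H](O[Si](C)(C)C(C)(C)C)[C@]2(C)[C@H]1C=O | intermediate
29 | CNP0159496.2 | COC(=O)C1=CC[C@H]2[C@](C)(CC[C@@H](O)C(C)=C)[C@@H](Cl)C[C@H](O)[C@]2(C)[C@H]1C=O | target

**Step count and risks**

Total step count: 20. Longest linear sequence: 20 steps (fully linear from 1 and 2).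

Steps most likely to fail:

1. Step 12 (key step). What may go wrong: reduction of the primary C6 radical before it cyclises (giving the uncyclised 5-methyl compound), or competing electron transfer to the acrylate. The fallback sets out from 17 and returns at 21. Me3SiI, CH2Cl2, −78 °C should open the cyclopropyl ketone by homoconjugate addition of iodide at C6 to give the primary iodide enol silane F1. Bu3SnH, AIBN, benzene, 80 °C (slow addition) should then close ring B by 6-endo radical cyclisation to the ring-closed β-methoxy ester F2. DBU, CH2Cl2 should finally eliminate methanol to give 21.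

2. Step 13. What may go wrong: slow conjugate addition of the hindered tetrasubstituted enol silane, with protodesilylation or 1,2-addition to acrolein taking over and facial control at C4 eroding. The fallback sets out from 21 and returns at 22. MeLi, THF, 0 °C, then allyl bromide, DMPU, −78 °C should give, by regiospecific lithium enolate allylation anti to the C10 methyl, the C4-allyl ketone F3. An aldehyde-selective Wacker oxidation (PdCl2(PhCN)2, CuCl2, AgNO2, t-BuOH/MeNO2, O2, rt) should then convert the terminal alkene into 22.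

3. Step 17. What may go wrong: ionisation instead of substitution at the neopentyl carbinol, leading to elimination or methyl migration. The fallback sets out from 25 and returns at 26. Redox epimerisation of the carbinol with (C5Ph5)Ru(CO)2Cl and catalytic t-BuOK in toluene should give the more stable equatorial 3β-alcohol F4 (it no longer suffers the 1,3-diaxial contact with the 1α-silyloxy group). SOCl2 with catalytic TiCl4 in CH2Cl2 at 0 °C (front-side, retentive chlorination of the chlorosulfite) should then give 26.

Further compounds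
F1 | step 12 | primary iodide enol silane (C6–I on C5, C3(OSiMe3)=C4 enol ether, acrylate intact) | CO/C=C(\[C@H](CO[Si](C)(C)C(C)(C)C)[C@]1(C)[C@@H](CI)C(C)=C(O[Si](C)(C)C)C[C@@H]1O[Si](C)(C)C(C)(C)C)C(=O)OC
F2 | step 12 | ring-closed β-methoxy ester (C7–OMe, C8–H; enol silane retained) | COC(=O)C1C(OC)C[C@H]2C(C)=C(O[Si](C)(C)C)C[C@H](O[Si](C)(C)C(C)(C)C)[C@]2(C)[C@H]1CO[Si](C)(C)C(C)(C)C
F3 | step 13 | C4-allyl ketone (allyl α, methyl β) | COC(=O)C1=CC[C@H]2[C@](C)(CC=C)C(=O)C[C@H](O[Si](C)(C)C(C)(C)C)[C@]2(C)[C@H]1CO[Si](C)(C)C(C)(C)C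
F4 | step 17 | 3β-alcohol (C3 epimer of 25) | COC(=O)C1=CC[C@H]2[C@](C)(CC[C@@H](O[Si](C)(C)C(C)(C)C)C(C)=C)[C@@H](O)C[C@H](O[Si](C)(C)C(C)(C)C)[C@]2(C)[C@H]1CO[Si](C)(C)C(C)(C)C
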